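**Plan**

Locants (spiro[5.5]undecane): C1 CH(OAc), C2 CH2, C3 C(Me)Cl, C4 CHBr, C5 CH2, C6 spiro, C7 C(Me)OH, C8/C9 CH2, C10 CHBr, C11 CMe2.
Retrosynthetic cuts, in order: O1–acetyl; C3–Cl and C4–Br (anti BrCl addition to a C3=C4 alkene); C3=C4 (ring-closing metathesis); C6–C11 together with C7–O (bromonium-initiated cyclisation with acetate capture); C1–C6 together with C2–C3 (three-component conjunctive cross-coupling); finally the alkenyl iodide (ynoate carbocupration).
Forward order: acyclic (Z)-alkenyl iodide, then a triene alcohol carrying C1, then ring B, then ring A, then the ring A halogens, then the acetate.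
Enabling feature: C1(O)–C2H2 of ring A is a vinylboron unit in disguise. C1–O is an oxidised C–B bond; C6, with C7(Me)(OH), is a masked tetrasubstituted alkene and so can be an sp2 migrating group on boron before ring B exists; C3 is the sp2 carbon of an isopropenyl electrophile.
Stereochemistry: C1 comes from the chiral Pd catalyst; C6, C7 and C10 are relayed from C1 and the (Z)-alkene geometry through a chair transition state; C3 and C4 come from hydroxyl-directed anti bromochlorination.

Key step: step 5

Remark: prop-1-en-2-yl trifluoromethanesulfonate (12) is taken as a purchasable reagent (otherwise one step from acetone); hydrolysis of ion 18 is assumed to give mainly the C1 acetate 19, and either monoacetate converges on diol 20 in the same pot.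

**Route**

Step 1
Reactants: 1 5-bromo-2-methylpent-2-ene; 2 ethyl but-2-ynoate
Product: 6 ethyl (2Z)-2-iodo-3,7-dimethylocta-2,6-dienoate, via Grignard reagent 3 (not isolated), via alkylcopper 4 (not isolated), via alkenylcopper 5 (not isolated)
Conditions: 1, Mg, THF, rt; CuBr·SMe2, THF, −78 °C; 2, −78 °C; I2, THF, −78 → −40 °C
Reagents that add atoms: iodine, II
Why: Syn-carbocupration of the ynoate places the homoprenyl group and copper cis, and iodinolysis of the configurationally stable alkenylcopper at −78 °C should retain this, so the (Z)-tetrasubstituted alkene is set here (organocopper addition to an alkynoate with electrophilic trapping).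

Step 2
Reactants: 6 ethyl (2Z)-2-iodo-3,7-dimethylocta-2,6-dienoate
Product: 7 (2Z)-2-iodo-3,7-dimethylocta-2,6-dien-1-ol
Conditions: DIBAL-H (2.2 equiv), CH2Cl2, −78 → 0 °C; Rochelle salt work-up
Reagents that add atoms: none
Why: DIBAL-H should reduce the ester to the allylic alcohol at low temperature without touching the alkenyl iodide or the alkene geometry (ester reduction).

Step 3
Reactants: 7 (2Z)-2-iodo-3,7-dimethylocta-2,6-dien-1-ol
Product: 8 (2Z)-1-bromo-2-iodo-3,7-dimethylocta-2,6-diene
Conditions: CBr4, PPh3, CH2Cl2, 0 °C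
Reagents that add atoms: carbon tetrabromide, BrC(Br)(Br)Br
Why: Appel bromination should convert the primary allylic alcohol to the bromide under neutral conditions that spare the acid-sensitive prenyl alkene and the C–I bond.

Step 4
Reactants: 8 (2Z)-1-bromo-2-iodo-3,7-dimethylocta-2,6-diene; 9 vinylmagnesium bromide
Product: 10 (4Z)-4-iodo-5,9-dimethyldeca-1,4,8-triene
Conditions: CuI (10 mol%), THF, −30 → 0 °C
Reagents that add atoms: none
Why: Copper-catalysed SN2 coupling at the primary allylic bromide should give the skipped diene, since SN2′ attack would have to form a quaternary centre and the hindered alkenyl iodide is inert at this temperature (Cu-catalysed Grignard allylic substitution).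

Step 5
Reactants: 10 (4Z)-4-iodo-5,9-dimethyldeca-1,4,8-triene; 11 4,4,5,5-tetramethyl-2-vinyl-1,3,2-dioxaborolane; 12 prop-1-en-2-yl trifluoromethanesulfonate
Product: 16 (4R,5Z)-2,6,10-trimethyl-5-(prop-2-en-1-yl)undeca-1,5,9-trien-4-ol, via alkenyllithium 13 (not isolated), via borate complex 14 (not isolated), via allylboronate 15 (not isolated)
Conditions: t-BuLi (2.0 equiv), Et2O, −78 °C; 11, −78 °C → rt; solvent switch to THF; Pd(OAc)2 (3 mol%), (Sp,Sp)-MandyPhos (3.6 mol%), KOTf, 12, 60 °C; then 3 M NaOH, 30% H2O2, 0 °C → rt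
Reagents that add atoms: hydrogen peroxide, OO
Why: Iodine–lithium exchange with retention gives 13, which adds to the boron of 11 to give the bis(alkenyl)borate 14; the cationic isopropenyl–Pd(II) species from 12 binds the unhindered B-vinyl group and triggers a 1,2-shift of the tetrasubstituted alkenyl group from boron to the internal vinyl carbon (alkene geometry retained) while Pd bonds to the terminal carbon, and reductive elimination then forms the CH2–C(Me)=CH2 bond. The closest known reaction type is the Pd/MandyPhos-catalysed three-component conjunctive cross-coupling of an alkenyllithium, a vinylboronic ester and an alkenyl triflate (bis(alkenyl)borate variant, giving α-chiral allylic boronic esters). No ring is closed in this operation; it joins three components around the future C1–C2 unit, and both new bonds (C1–C6 and C2–C3) later lie in ring A, which is closed by metathesis in step 8. The one new stereocentre (the boron-bearing carbon, later C1) should be set by the chiral ligand through face-selective binding of the vinylborate and anti addition of Pd and the migrating group, and is transferred to oxygen with retention in the oxidation of 15; the ligand antipode is the remedy if the sense proves opposite. The step needs activation of the B-vinyl group in preference to direct Suzuki-type transmetallation and to the other alkenes, which the steric shielding of the tetrasubstituted alkenyl group and the cationic, iodide-scavenged Pd centre should secure.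

Step 6
Reactants: 16 (4R,5Z)-2,6,10-trimethyl-5-(prop-2-en-1-yl)undeca-1,5,9-trien-4-ol
Product: 17 (4R,5Z)-2,6,10-trimethyl-5-(prop-2-en-1-yl)undeca-1,5,9-trien-4-yl acetate
Conditions: Ac2O, pyridine, DMAP (cat.), CH2Cl2, 0 °C → rt
Reagents that add atoms: acetic anhydride, CC(=O)OC(C)=O
Why: DMAP-catalysed acylation of the secondary allylic alcohol installs the acetate that later acts as the internal nucleophile, with no stereocentre touched (esterification).

Step 7
Reactants: 17 (4R,5Z)-2,6,10-trimethyl-5-(prop-2-en-1-yl)undeca-1,5,9-trien-4-yl acetate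
Product: 20 (1R,2R,4R)-4-bromo-2-[(1R)-1-hydroxy-3-methylbut-3-en-1-yl]-1,3,3-trimethyl-2-(prop-2-en-1-yl)cyclohexan-1-ol, via dioxanylium ion 18 (not isolated), via hydroxy acetate 19 (not isolated)
Conditions: Et2SBr·SbCl5Br (BDSB, 1.1 equiv), MeNO2, −25 °C, 5 min; aq. NaHCO3; then K2CO3, MeOH, rt
Reagents that add atoms: bromodiethylsulfonium bromopentachloroantimonate, CC[S+](Br)CC.Cl[Sb-](Cl)(Cl)(Cl)(Cl)Br
Why: Br+ transfer to the most accessible trisubstituted (prenyl) alkene should trigger a chair-like cation–olefin cyclisation in which the tetrasubstituted alkene attacks through its allyl-bearing carbon and the acetate carbonyl oxygen captures the tertiary cation anti through a chair 1,3-dioxan-2-ylium ion, so that C10 (Br equatorial), C6 (from the Z geometry) and C7 (anti addition) are set relative to C1 (C1–H in the alkene plane by A(1,3) strain, C1–O anti to the new C–C bond); hydrolysis and methanolysis then give the diol (bromonium-induced polyene cyclisation with neighbouring-group termination).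

Step 8
Reactants: 20 (1R,2R,4R)-4-bromo-2-[(1R)-1-hydroxy-3-methylbut-3-en-1-yl]-1,3,3-trimethyl-2-(prop-2-en-1-yl)cyclohexan-1-ol
Product: 21 (1R,6R,7R,10R)-10-bromo-3,7,11,11-tetramethylspiro[5.5]undec-3-ene-1,7-diol
Conditions: Grubbs second-generation catalyst (5 mol%), CH2Cl2, 40 °C
Reagents that add atoms: none
Why: Ring-closing metathesis of the allyl and 2-methylallyl groups should close ring A as a trisubstituted cyclohexene next to the quaternary centre with loss of ethene, the hydroxyls and the secondary bromide being tolerated by the Ru carbene.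

Step 9
Reactants: 21 (1R,6R,7R,10R)-10-bromo-3,7,11,11-tetramethylspiro[5.5]undec-3-ene-1,7-diol
Product: 22 (1R,3S,4S,6R,7R,10R)-4,10-dibromo-3-chloro-3,7,11,11-tetramethylspiro[5.5]undecane-1,7-diol
Conditions: NBS (1.1 equiv), ClTi(OiPr)3 (1.1 equiv), CH2Cl2/hexanes, −20 °C
Reagents that add atoms: N-bromosuccinimide, O=C1CCC(=O)N1Br; chlorotitanium triisopropoxide, CC(C)O[Ti](Cl)(OC(C)C)OC(C)C
Why: The titanium alkoxide of the C1 hydroxyl should deliver chloride to the tertiary C3 on its own face (1,3-cis) while Br+ adds anti at C4 on the face not shielded by the axial C7 of ring B, giving the Markovnikov trans-bromochloride with Cl cis to O1 (hydroxyl-directed Ti-mediated alkene bromochlorination).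

Step 10
Reactants: 22 (1R,3S,4S,6R,7R,10R)-4,10-dibromo-3-chloro-3,7,11,11-tetramethylspiro[5.5]undecane-1,7-diol
Product: 23 (1R,3S,4S,6R,7R,10R)-4,10-dibromo-3-chloro-7-hydroxy-3,7,11,11-tetramethylspiro[5.5]undecan-1-yl acetate
Conditions: Ac2O, pyridine, DMAP (cat.), CH2Cl2, 0 °C → rt
Reagents that add atoms: acetic anhydride, CC(=O)OC(C)=O
Why: The equatorial secondary hydroxyl should be acetylated selectively because the tertiary C7 hydroxyl does not react under these conditions (selective esterification).

**Compound list**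

1 | 5-bromo-2-methylpent-2-ene | CC(C)=CCCBr | starting material
2 | ethyl but-2-ynoate | CC#CC(=O)OCC | starting material
3 | (4-methylpent-3-en-1-yl)magnesium bromide | CC(C)=CCC[Mg]Br | intermediate
4 | (4-methylpent-3-en-1-yl)copper | CC(C)=CCC[Cu] | intermediate
5 | ethyl (2Z)-2-cuprio-3,7-dimethylocta-2,6-dienoate | CCOC(=O)/C([Cu])=C(\C)CCC=C(C)C | intermediate
6 | ethyl (2Z)-2-iodo-3,7-dimethylocta-2,6-dienoate | CCOC(=O)/C(I)=C(\C)CCC=C(C)C | intermediate
7 | (2Z)-2-iodo-3,7-dimethylocta-2,6-dien-1-ol | OC/C(I)=C(\C)CCC=C(C)C | intermediate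
8 | (2Z)-1-bromo-2-iodo-3,7-dimethylocta-2,6-diene | BrC/C(I)=C(\C)CCC=C(C)C | intermediate
9 | vinylmagnesium bromide | C=C[Mg]Br | starting material
10 | (4Z)-4-iodo-5,9-dimethyldeca-1,4,8-triene | C=CC/C(I)=C(\C)CCC=C(C)C | intermediate
11 | 4,4,5,5-tetramethyl-2-vinyl-1,3,2-dioxaborolane | C=CB1OC(C)(C)C(C)(C)O1 | starting material
12 | prop-1-en-2-yl trifluoromethanesulfonate | C=C(C)OS(=O)(=O)C(F)(F)F | starting material
13 | [(4E)-5,9-dimethyldeca-1,4,8-trien-4-yl]lithium | C=CC/C([Li])=C(\C)CCC=C(C)C | intermediate
14 | lithium [(4E)-5,9-dimethyldeca-1,4,8-trien-4-yl](ethenyl)(2,3-dimethylbutane-2,3-diolato)borate | [Li+].C=C[B-]1(OC(C)(C)C(C)(C)O1)/C(CC=C)=C(/C)CCC=C(C)C | intermediate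
15 | 2-[(4R,5Z)-2,6,10-trimethyl-5-(prop-2-en-1-yl)undeca-1,5,9-trien-4-yl]-4,4,5,5-tetramethyl-1,3,2-dioxaborolane | C=C(C)C[C@@H](B1OC(C)(C)C(C)(C)O1)/C(CC=C)=C(/C)CCC=C(C)C | intermediate
16 | (4R,5Z)-2,6,10-trimethyl-5-(prop-2-en-1-yl)undeca-1,5,9-trien-4-ol | C=C(C)C[C@@H](O)/C(CC=C)=C(/C)CCC=C(C)C | intermediate
17 | (4R,5Z)-2,6,10-trimethyl-5-(prop-2-en-1-yl)undeca-1,5,9-trien-4-yl acetate | CC(=O)O[C@H](CC(C)=C)/C(CC=C)=C(/C)CCC=C(C)C | intermediate
18 | (4R,4aR,6R,8aR)-6-bromo-2,5,5,8a-tetramethyl-4-(2-methylprop-2-en-1-yl)-4a-(prop-2-en-1-yl)-4a,5,6,7,8,8a-hexahydro-4H-1,3-benzodioxin-2-ylium bromopentachloroantimonate | C=C(C)C[C@H]1OC(C)=[O+][C@]2(C)CC[C@@H](Br)C(C)(C)[C@]12CC=C.Cl[Sb-](Cl)(Cl)(Cl)(Cl)Br | intermediate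
19 | (1R)-1-[(1R,3R,6R)-3-bromo-6-hydroxy-2,2,6-trimethyl-1-(prop-2-en-1-yl)cyclohexyl]-3-methylbut-3-en-1-yl acetate | CC(=O)O[C@H](CC(C)=C)[C@@]1(CC=C)C(C)(C)[C@H](Br)CC[C@@]1(C)O | intermediate
20 | (1R,2R,4R)-4-bromo-2-[(1R)-1-hydroxy-3-methylbut-3-en-1-yl]-1,3,3-trimethyl-2-(prop-2-en-1-yl)cyclohexan-1-ol | C=C(C)C[C@@H](O)[C@@]1(CC=C)C(C)(C)[C@H](Br)CC[C@@]1(C)O | intermediate
21 | (1R,6R,7R,10R)-10-bromo-3,7,11,11-tetramethylspiro[5.5]undec-3-ene-1,7-diol | O[C@@H]1CC(C)=CC[C@@]12C(C)(C)[C@H](Br)CC[C@@]2(C)O | intermediate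
22 | (1R,3S,4S,6R,7R,10R)-4,10-dibromo-3-chloro-3,7,11,11-tetramethylspiro[5.5]undecane-1,7-diol | O[C@@H]1C[C@](C)(Cl)[C@@H](Br)C[C@@]12C(C)(C)[C@H](Br)CC[C@@]2(C)O | intermediate
23 | (1R,3S,4S,6R,7R,10R)-4,10-dibromo-3-chloro-7-hydroxy-3,7,11,11-tetramethylspiro[5.5]undecan-1-yl acetate | CC(=O)O[C@@H]1C[C@](C)(Cl)[C@@H](Br)C[C@@]12C(C)(C)[C@H](Br)CC[C@@]2(C)O | target

**Totals**

Total step count: 10. Longest linear sequence: 10 steps (1 → 23).

**Steps most likely to fail**

Step 5. What may go wrong: direct transmetallation of an alkenyl group from the borate to palladium (Suzuki-type diene formation), a slow 1,2-shift of the hindered tetrasubstituted alkenyl group, catalyst inhibition by iodide, or insufficient face selectivity at the vinyl group. Fallback (the C1 stereocentre is built by carbonyl allylation instead): starting from 10, iodine–lithium exchange (t-BuLi, Et2O, −78 °C) and formylation with DMF should give the enal (2Z)-3,7-dimethyl-2-(prop-2-en-1-yl)octa-2,6-dienal F1. Enantioselective methallylboration of this aldehyde with (+)-B-(2-methylallyl)diisopinocampheylborane (Et2O, −78 °C; NaOH/H2O2 work-up) should then give 16, where the route is rejoined.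

Step 7. What may go wrong: bromonium formation at the tetrasubstituted or the 1,1-disubstituted alkene, ionisation of the allylic acetate by the Lewis-acidic reagent, proton loss from the tertiary cation instead of acetate capture, or poor facial control in the open-chain transition state. Fallback (the order of ring construction is reversed): starting from 17, ring-closing metathesis (Grubbs second-generation catalyst, CH2Cl2, 40 °C) should first give the cyclic acetate (1R,6Z)-3-methyl-6-(6-methylhept-5-en-2-ylidene)cyclohex-3-en-1-yl acetate F2, in which A(1,3) strain holds the acetate axial and the terminal alkenes are gone. Bromonium cyclisation with 2,4,4,6-tetrabromocyclohexa-2,5-dienone (MeNO2, 0 °C; aqueous work-up) should then proceed anti to the axial acetate to give (1R,6R,7R,10R)-10-bromo-7-hydroxy-3,7,11,11-tetramethylspiro[5.5]undec-3-en-1-yl acetate F3. K2CO3/MeOH converts this into 21, where the route is rejoined.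

Step 9. What may go wrong: transannular capture of the bromonium ion by the C7 hydroxyl (bromoetherification), diaxial opening that gives the C3/C4-epimeric trans pair, or anti-Markovnikov opening. Fallback (hydroxyl direction is replaced by steric control on a protected substrate): starting from 21, TMSOTf/2,6-lutidine (CH2Cl2, −78 °C) should give (1R,6R,7R,10R)-10-bromo-3,7,11,11-tetramethyl-1,7-bis[(trimethylsilyl)oxy]spiro[5.5]undec-3-ene F4. Tetraethylammonium dichlorobromate (CH2Cl2, −78 °C) should then add Br to the C4 face away from the axial silyloxy-bearing C7 and chloride to C3, giving (1R,3S,4S,6R,7R,10R)-4,10-dibromo-3-chloro-3,7,11,11-tetramethyl-1,7-bis[(trimethylsilyl)oxy]spiro[5.5]undecane F5. K2CO3/MeOH removes both silyl groups to give 22, where the route is rejoined.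

Further compounds
F1 | step 5 | (2Z)-3,7-dimethyl-2-(prop-2-en-1-yl)octa-2,6-dienal | O=C/C(CC=C)=C(/C)CCC=C(C)C
F2 | step 7 | (1R,6Z)-3-methyl-6-(6-methylhept-5-en-2-ylidene)cyclohex-3-en-1-yl acetate | CC(=O)O[C@@H]1CC(C)=CC/C1=C(\C)CCC=C(C)C
F3 | step 7 | (1R,6R,7R,10R)-10-bromo-7-hydroxy-3,7,11,11-tetramethylspiro[5.5]undec-3-en-1-yl acetate | CC(=O)O[C@@H]1CC(C)=CC[C@@]12C(C)(C)[C@H](Br)CC[C@@]2(C)O
F4 | step 9 | (1R,6R,7R,10R)-10-bromo-3,7,11,11-tetramethyl-1,7-bis[(trimethylsilyl)oxy]spiro[5.5]undec-3-ene | C[Si](C)(C)O[C@@H]1CC(C)=CC[C@@]12C(C)(C)[C@H](Br)CC[C@@]2(C)O[Si](C)(C)C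
F5 | step 9 | (1R,3S,4S,6R,7R,10R)-4,10-dibromo-3-chloro-3,7,11,11-tetramethyl-1,7-bis[(trimethylsilyl)oxy]spiro[5.5]undecane | C[Si](C)(C)O[C@@H]1C[C@](C)(Cl)[C@@H](Br)C[C@@]12C(C)(C)[C@H](Br)CC[C@@]2(C)O[Si](C)(C)C
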